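**Retrosynthetic overview**

1. The bicyclic core is numbered as a 2H-chromene (O1, C2, C3=C4, C4a, C5, C6, C7, C8, C8a). The C8 quaternary centre is made last, by ligand-controlled Pd transfer of the prenyl group from the side-chain prenyl ester onto C8 of an aromatic 6-acyl-5,7-dihydroxychromene; the same event frees the acid.
2. Enabling feature: the carbocycle C4a–C5–C6–C7–C8–C8a carries oxygen on the alternate atoms C5, C7 and C8a (phloroglucinol pattern), and the fused 2H-pyran O1–C2–C3=C4–C4a=C8a is the valence tautomer of a C4a-alkylidene 1-oxatriene. C5–C4a–C8a is therefore a prenylidenemalonyl unit and C6–C7–C8 the backbone of a β-diketone.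
3. Key disconnection: C5–C6 and C8–C8a, made in one pot by double C-acylation of a 1,3-bis(silyloxy)diene with 2-(3-methylbut-2-enylidene)malonyl dichloride, followed in the same flask by aromatisation and oxa-6π closure. The carbocycle forms first, the pyran second.
4. The diketone comes from (S)-limonene: cleavage of the ring C1–C2 bond keeps C4 as the side-chain stereocentre, the aldehyde arm gives the E-enoate (Wittig), and the methyl ketone is acylated with the (R)-2-methylbutanoyl unit.

Key step: step 11

Remark: (S)-(−)-limonene and (R)-2-methylbutanoic acid are taken as purchasable in high enantiomeric purity; locants C7, C9 and C11 in steps 7, 8 and 11 refer to the tridecenoate chain of 14.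

**Route**

Step 1
Reactants: 1 (S)-(−)-limonene
Product: 2 (4S)-limonene 1,2-oxide (cis/trans mixture at the epoxide)
Conditions: mCPBA (1.0 equiv), NaHCO3, CH2Cl2, 0 °C
Reagents that add atoms: mCPBA, OOC(=O)c1cccc(Cl)c1
Why: Prilezhaev epoxidation is selective for the more electron-rich trisubstituted ring alkene over the 1,1-disubstituted isopropenyl group; C4 is not involved and both epoxide diastereomers converge in step 2.

Step 2
Reactants: 2 (4S)-limonene 1,2-oxide
Product: 3 (3S)-6-oxo-3-(prop-1-en-2-yl)heptanal
Conditions: H5IO6 (1.1 equiv), THF/H2O, 0 → 20 °C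
Reagents that add atoms: water, O
Why: Epoxide hydrolysis and Malaprade glycol cleavage in one flask cut the C1–C2 bond of the terpene ring, so the ring stereocentre survives as an acyclic centre that is β to the aldehyde and γ to the ketone and cannot epimerise.

Step 3
Reactants: 4 2-bromopropanoyl bromide; 5 3-methylbut-2-en-1-ol (prenol)
Product: 6 3-methylbut-2-en-1-yl 2-bromopropanoate (racemic)
Conditions: pyridine (1.1 equiv), CH2Cl2, 0 °C
Reagents that add atoms: none
Why: Esterification of the allylic alcohol with the acyl bromide under pyridine buffering; the stereocentre of 6 is erased in step 4.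

Step 4
Reactants: 6 3-methylbut-2-en-1-yl 2-bromopropanoate; 7 triphenylphosphine
Product: 9 3-methylbut-2-en-1-yl 2-(triphenylphosphoranylidene)propanoate, via phosphonium bromide 8 (not isolated)
Conditions: toluene, 80 °C; then 1 M NaOH, CH2Cl2, 20 °C
Reagents that add atoms: none
Why: SN2 quaternisation of the phosphine by the α-bromo ester and deprotonation of the salt give the ester-stabilised ylide (standard Wittig reagent preparation).

Step 5
Reactants: 3 (3S)-6-oxo-3-(prop-1-en-2-yl)heptanal; 9 prenyl 2-(triphenylphosphoranylidene)propanoate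
Product: 10 3-methylbut-2-en-1-yl (2E,5S)-2-methyl-8-oxo-5-(prop-1-en-2-yl)non-2-enoate
Conditions: CH2Cl2, 20 °C
Reagents that add atoms: none
Why: Wittig olefination with a stabilised α-methyl ylide is aldehyde-selective (the methyl ketone is inert), non-basic (no aldol of the keto aldehyde) and E-selective, which sets the 2E alkene.

Step 6
Reactants: 11 (R)-2-methylbutanoic acid; 12 1H-benzotriazole
Product: 13 (2R)-1-(1H-benzotriazol-1-yl)-2-methylbutan-1-one
Conditions: SOCl2 (1.0 equiv), 12 (4 equiv), CH2Cl2, 20 °C
Reagents that add atoms: none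
Why: N-Acylbenzotriazole formation through a benzotriazole-activated sulfinyl intermediate needs no base, so no ketene forms and the R centre should be retained.

Step 7
Reactants: 10 keto enoate; 13 (R)-N-acylbenzotriazole
Product: 14 3-methylbut-2-en-1-yl (2E,5S,11R)-2,11-dimethyl-8,10-dioxo-5-(prop-1-en-2-yl)tridec-2-enoate
Conditions: LiHMDS (2.1 equiv), THF, −78 °C; then 13, −78 → −30 °C; AcOH
Reagents that add atoms: none
Why: Kinetic deprotonation at −78 °C takes the methyl rather than the methylene of the ketone, the lithium enolate is C-acylated by the N-acylbenzotriazole (Claisen-type acylation) faster than the shielded tertiary α-C–H of 13 is removed, and the second equivalent of base stores the product as its diketonate.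

Step 8
Reactants: 14 β-diketone
Product: 16 3-methylbut-2-en-1-yl (2E,5R,11R)-2,11-dimethyl-5-(prop-1-en-2-yl)-8,10-bis(trimethylsilyloxy)trideca-2,7,9-trienoate, via dilithium dianion 15 (not isolated)
Conditions: LDA (2.1 equiv), THF, −78 → −40 °C; TMSCl (2.4 equiv), −78 → 0 °C; pentane, filtration under Ar
Reagents that add atoms: chlorotrimethylsilane, C[Si](C)(C)Cl
Why: β-Diketone dianion formation removes the second proton from the less substituted α′ methylene (C7) and not from the methine C11, so the R centre is kept, and O,O-silylation of the dienediolate gives the Chan-type 1,3-bis(silyloxy)diene (enol ether geometry inconsequential; the 5R descriptor reflects a CIP priority change only).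

Step 9
Reactants: 17 3-methylbut-2-enal (prenal); 18 malonic acid
Product: 19 2-(3-methylbut-2-en-1-ylidene)propanedioic acid
Conditions: pyridine (2 equiv), piperidine (5 mol %), 0 → 20 °C; cold 1 M HCl
Reagents that add atoms: none
Why: Knoevenagel condensation, kept at or below 20 °C so that it stops before Doebner decarboxylation.

Step 10
Reactants: 19 prenylidenemalonic acid
Product: 20 2-(3-methylbut-2-en-1-ylidene)propanedioyl dichloride
Conditions: 1-chloro-N,N,2-trimethylprop-1-en-1-amine (2.1 equiv), CH2Cl2, 0 → 20 °C; used as solution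
Reagents that add atoms: 1-chloro-N,N,2-trimethylprop-1-en-1-amine (Ghosez reagent), CC(C)=C(Cl)N(C)C
Why: The α-chloroenamine converts both acids into acid chlorides under neutral conditions with only an amide as by-product, avoiding HCl that could lactonise the dienyl acid; 20 may equilibrate with its 6-chloro-2H-pyran valence tautomer, which delivers the same two acyl carbons.

Step 11
Reactants: 16 1,3-bis(silyloxy)diene; 20 prenylidenemalonyl dichloride
Product: 23 3-methylbut-2-en-1-yl (2E,5R)-6-{5,7-dihydroxy-2,2-dimethyl-6-[(2R)-2-methylbutanoyl]-2H-chromen-8-yl}-2-methyl-5-(prop-1-en-2-yl)hex-2-enoate, via acyl chloride 21 (not isolated), via prenylidene trione 22 (not isolated)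
Conditions: 20 (1.05 equiv), CH2Cl2 (0.02 M), −78 → 20 °C; then DMAP (0.2 equiv), 20 °C; aq citric acid
Reagents that add atoms: none
Why: Proposed new method: the terminal carbon C7 of the bis(silyloxy)diene, its most nucleophilic position, attacks one acyl chloride of 20 with loss of TMSCl (future C8–C8a bond, giving 21), and the remaining β-silyloxy enone then C-acylates at C9 with the second acyl chloride in a 6-exo-trig closure (future C5–C6 bond, second TMSCl) to give trione 22. 22 enolises towards the aromatic triol, whose C4a-alkylidene tautomer is an o-quinone methide, and a thermal disrotatory oxa-6π electrocyclisation closes the 2H-pyran. The closest known reaction types are the formal [3+3] cyclisations of Chan-type 1,3-bis(silyloxy)dienes with 1,3-dielectrophiles, the Effenberger cyclisation of enol ethers with malonyl dichloride and the Knoevenagel/oxa-6π chromenylation of acylphloroglucinols. No stereocentre is created (C8 becomes an aromatic carbon) and the two existing centres are not enolised under these neutral conditions. The step needs C- over O-acylation in the ring closure, secured because the O-acyl isomer is an enol lactone that cannot tautomerise to a stable hydroxypyranone (its C3 is blocked by the alkylidene) and is returned by DMAP-catalysed acyl transfer while the C-acylated product aromatises irreversibly; it also needs pyran closure onto the C8a oxygen rather than the C5 oxygen, secured because the C5 oxygen is locked in the hydrogen-bonded chelate with the C6 acyl group. Both acyl chlorides of 20 are equivalent, so the first acylation raises no regiochemical question.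

Step 12
Reactants: 23 chromene prenyl ester
Product: 24 (2E,5R)-6-{(8R)-7-hydroxy-2,2-dimethyl-6-[(2R)-2-methylbutanoyl]-8-(3-methylbut-2-en-1-yl)-5-oxo-5,8-dihydro-2H-chromen-8-yl}-2-methyl-5-(prop-1-en-2-yl)hex-2-enoic acid (CNP0184919.1)
Conditions: Pd2(dba)3 (2.5 mol %), (S,S)-DACH-phenyl Trost ligand (7.5 mol %), Et3N (0.2 equiv), THF, 25 °C; pH 4 buffer
Reagents that add atoms: none
Why: Proposed new method: Pd(0) ionises the prenyl ester to a (1,1-dimethylallyl)palladium cation paired with the substrate's own carboxylate; after proton shift the acylphloroglucinol phenoxide attacks the unsubstituted allyl terminus through C8, which gives the linear prenyl group, dearomatises the ring to the vinylogous acid of the target and leaves the free carboxylic acid. O-Prenyl ethers and re-formed prenyl ester re-ionise, so the irreversible C8 alkylation is the sink. The C8 configuration is to be set by the chiral ligand pocket (facial discrimination of the prochiral arene nucleophile; the remote side-chain centre should exert negligible induction), and the ligand enantiomer that delivers 8R is to be fixed in a screen. The closest known reaction types are Pd-catalysed allyl transfer from allyl esters to 1,3-dicarbonyl C-nucleophiles, Pd-catalysed dearomative prenylation of acylphloroglucinols and Tsuji–Trost asymmetric allylic alkylation and dearomatisation of prochiral phenol and enolate nucleophiles.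

**Compound list**

1 | (S)-(−)-limonene, (4S)-1-methyl-4-(prop-1-en-2-yl)cyclohex-1-ene | CC1=CC[C@H](CC1)C(C)=C | starting material
2 | (4S)-1-methyl-4-(prop-1-en-2-yl)-7-oxabicyclo[4.1.0]heptane (limonene 1,2-oxide, cis/trans mixture) | CC12OC1C[C@H](CC2)C(C)=C | intermediate
3 | (3S)-6-oxo-3-(prop-1-en-2-yl)heptanal | O=CC[C@H](CCC(C)=O)C(C)=C | intermediate
4 | 2-bromopropanoyl bromide (racemic) | CC(Br)C(=O)Br | starting material
5 | 3-methylbut-2-en-1-ol (prenol) | CC(C)=CCO | starting material
6 | 3-methylbut-2-en-1-yl 2-bromopropanoate (racemic) | CC(Br)C(=O)OCC=C(C)C | intermediate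
7 | triphenylphosphine | c1ccc(cc1)P(c1ccccc1)c1ccccc1 | starting material
8 | [1-(3-methylbut-2-en-1-yloxy)-1-oxopropan-2-yl]triphenylphosphonium bromide | CC(C(=O)OCC=C(C)C)[P+](c1ccccc1)(c1ccccc1)c1ccccc1.[Br-] | intermediate
9 | 3-methylbut-2-en-1-yl 2-(triphenylphosphoranylidene)propanoate | CC(C(=O)OCC=C(C)C)=P(c1ccccc1)(c1ccccc1)c1ccccc1 | intermediate
10 | 3-methylbut-2-en-1-yl (2E,5S)-2-methyl-8-oxo-5-(prop-1-en-2-yl)non-2-enoate | CC(C)=CCOC(=O)/C(C)=C/C[C@H](CCC(C)=O)C(C)=C | intermediate
11 | (R)-2-methylbutanoic acid | CC[C@@H](C)C(=O)O | starting material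
12 | 1H-benzotriazole | c1ccc2[nH]nnc2c1 | starting material
13 | (2R)-1-(1H-benzotriazol-1-yl)-2-methylbutan-1-one | CC[C@@H](C)C(=O)n1nnc2ccccc12 | intermediate
14 | 3-methylbut-2-en-1-yl (2E,5S,11R)-2,11-dimethyl-8,10-dioxo-5-(prop-1-en-2-yl)tridec-2-enoate | CC(C)=CCOC(=O)/C(C)=C/C[C@H](CCC(=O)CC(=O)[C@H](C)CC)C(C)=C | intermediate
15 | dilithium 7,9-dienediolate of 14 (dianion at C7 and C9) | CC(C)=CCOC(=O)/C(C)=C/C[C@H](CC=C([O-])C=C([O-])[C@H](C)CC)C(C)=C.[Li+].[Li+] | intermediate
16 | 3-methylbut-2-en-1-yl (2E,5R,11R)-2,11-dimethyl-5-(prop-1-en-2-yl)-8,10-bis(trimethylsilyloxy)trideca-2,7,9-trienoate | CC(C)=CCOC(=O)/C(C)=C/C[C@H](CC=C(O[Si](C)(C)C)C=C(O[Si](C)(C)C)[C@H](C)CC)C(C)=C | intermediate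
17 | 3-methylbut-2-enal (prenal) | CC(C)=CC=O | starting material
18 | malonic acid | OC(=O)CC(=O)O | starting material
19 | 2-(3-methylbut-2-en-1-ylidene)propanedioic acid | CC(C)=CC=C(C(=O)O)C(=O)O | intermediate
20 | 2-(3-methylbut-2-en-1-ylidene)propanedioyl dichloride | CC(C)=CC=C(C(=O)Cl)C(=O)Cl | intermediate
21 | C7-acylated acyl chloride (14 skeleton bearing the 2-(chlorocarbonyl)-5-methylhexa-2,4-dienoyl group at C7, C10 enol silyl ether; C7 epimers) | CC(C)=CCOC(=O)/C(C)=C/C[C@H](CC(C(=O)C(=CC=C(C)C)C(=O)Cl)C(=O)C=C(O[Si](C)(C)C)[C@H](C)CC)C(C)=C | intermediate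
22 | 6-(3-methylbut-2-en-1-ylidene)-2-[(2R)-2-methylbutanoyl]-4-alkylcyclohexane-1,3,5-trione, enol form (alkyl = the limonene-derived side chain) | CC(C)=CCOC(=O)/C(C)=C/C[C@H](CC1C(=O)C(=CC=C(C)C)C(=O)C(C(=O)[C@H](C)CC)=C1O)C(C)=C | intermediate
23 | 3-methylbut-2-en-1-yl (2E,5R)-6-{5,7-dihydroxy-2,2-dimethyl-6-[(2R)-2-methylbutanoyl]-2H-chromen-8-yl}-2-methyl-5-(prop-1-en-2-yl)hex-2-enoate | CC(C)=CCOC(=O)/C(C)=C/C[C@H](Cc1c(O)c(C(=O)[C@H](C)CC)c(O)c2C=CC(C)(C)Oc12)C(C)=C | intermediate
24 | (2E,5R)-6-{(8R)-7-hydroxy-2,2-dimethyl-6-[(2R)-2-methylbutanoyl]-8-(3-methylbut-2-en-1-yl)-5-oxo-5,8-dihydro-2H-chromen-8-yl}-2-methyl-5-(prop-1-en-2-yl)hex-2-enoic acid | C=C(C)[C@H](C/C=C(\C)C(=O)O)C[C@]1(CC=C(C)C)C(O)=C(C(=O)[C@H](C)CC)C(=O)C2=C1OC(C)(C)C=C2 | target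

**Step count and risks**

Total step count: 12. Longest linear sequence: 7 steps (steps 1, 2, 5, 7, 8, 11, 12).

Steps most likely to fail:

1. Step 11 (proposed new method). The ring closure may run through oxygen instead of carbon, the second acylation may occur between molecules and give oligomers, or the diacid chloride may decompose before it is intercepted. The fallback uses known chemistry, sets out from 16 and returns at 23. 16 is acylated at its terminal carbon with methyl malonyl chloride (CH2Cl2, −78 → 20 °C, aqueous work-up; γ-acylation of a bis(silyloxy)diene by an acid chloride) to give the trioxo ester F1. F1 is closed by a biomimetic Claisen cyclisation of the 3,5,7-trioxo ester type (KOt-Bu, THF, 0 °C) to the C-alkylated acylphloroglucinol F2. F2 is condensed with prenal 17 (ethylenediammonium diacetate, toluene, 80 °C; Knoevenagel/oxa-6π chromenylation through the non-chelated hydroxyl) to give 23.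

2. Step 12 (proposed new method). Facial selectivity at C8 may be poor, ionisation of the hindered prenyl ester may be slow, or alkylation may occur through oxygen or at C4a. The fallback uses known chemistry, sets out from 23 and returns at 24. Classical base-mediated dearomative C-prenylation with prenyl bromide (NaH, toluene, 0 °C) gives the C8-prenylated prenyl ester F3 as both C8 epimers, which are diastereomers and are separated by chromatography. The prenyl ester of the 8R epimer is then cleaved with Pd(OAc)2/TPPTS and diethylamine in MeCN/H2O to give 24.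

3. Step 8. Proton abstraction may occur at the wrong site: at C11–H, which would erode the R configuration, or at the γ-CH2 of the enoate, which would scramble the alkene. The fallback avoids strong base, sets out from 14 and returns at 16. Soft enolisation with TMSCl/Et3N (CH2Cl2, 20 °C) gives the mono silyl enol ether F4 (O-silyl regioisomers interconvert), and a second soft enolisation with TMSOTf/Et3N (Et2O, 0 °C) at the less hindered C7 methylene gives 16.

**Further compounds**

F1 | step 11 | 3-methylbut-2-en-1-yl (2E,5R,11R)-7-(3-methoxy-3-oxopropanoyl)-2,11-dimethyl-8,10-dioxo-5-(prop-1-en-2-yl)tridec-2-enoate (C7 epimers) | CC(C)=CCOC(=O)/C(C)=C/C[C@H](CC(C(=O)CC(=O)OC)C(=O)CC(=O)[C@H](C)CC)C(C)=C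
F2 | step 11 | 3-methylbut-2-en-1-yl (2E,5R)-2-methyl-6-{2,4,6-trihydroxy-3-[(2R)-2-methylbutanoyl]phenyl}-5-(prop-1-en-2-yl)hex-2-enoate | CC(C)=CCOC(=O)/C(C)=C/C[C@H](Cc1c(O)cc(O)c(C(=O)[C@H](C)CC)c1O)C(C)=C
F3 | step 12 | 3-methylbut-2-en-1-yl ester of 24 (8R epimer after separation) | C=C(C)[C@H](C/C=C(\C)C(=O)OCC=C(C)C)C[C@]1(CC=C(C)C)C(O)=C(C(=O)[C@H](C)CC)C(=O)C2=C1OC(C)(C)C=C2
F4 | step 8 | 3-methylbut-2-en-1-yl (2E,5S,11R)-2,11-dimethyl-8-oxo-5-(prop-1-en-2-yl)-10-(trimethylsilyloxy)trideca-2,9-dienoate | CC(C)=CCOC(=O)/C(C)=C/C[C@H](CCC(=O)C=C(O[Si](C)(C)C)[C@H](C)CC)C(C)=C
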